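Ring C of the flavanone is disconnected at O1–C8a and C4–C4a. The feature exploited is that ring A bears O1 (on C8a) and the C4 carbonyl (on C4a) on adjacent carbons, the pattern produced when a nucleophile adds to an aryne and the aryl anion is trapped by an acyl group. In one operation the alkoxide of a chiral β-hydroxy ester adds to a chlorine-biased aryne and the anion closes ring C on the ester, the C2 stereocentre being carried in unchanged. The precursors are an ortho-silylaryl triflate (chloro, benzyloxy) and an ethyl (3S)-3-aryl-3-hydroxypropanoate holding the silyl-protected trans-diol of the dimethylchromane.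

Key step: step 12

Remark: the chromanone half is numbered as a flavanone (rings A and C, O1 to C8a) and the dimethylpyran half as a chromane; the target is read as the (2S)-flavanone carrying a trans-(3R,4S)-chromanediol. Bn = benzyl, TBS = tert-butyldimethylsilyl, Tf = trifluoromethanesulfonyl.

**Hydroxy ester fragment**

Step 1
Reactants: 1 3,4-dihydroxybenzaldehyde; 2 3-chloro-3-methylbut-1-yne
Product: 3 3-hydroxy-4-[(2-methylbut-3-yn-2-yl)oxy]benzaldehyde
Conditions: K2CO3 (1.1 equiv), KI, CuI (cat.), DMF, 60 °C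
Reagents that add atoms: none
Why: Copper-assisted Williamson-type propargylic etherification: with one equivalent of carbonate only the 4-OH, made the more acidic phenol by the para formyl group, is ionised, so the tertiary propargyl ether should form at O4 and O3 stays free.

Step 2
Reactants: 3 3-hydroxy-4-[(2-methylbut-3-yn-2-yl)oxy]benzaldehyde
Product: 4 3-(benzyloxy)-4-[(2-methylbut-3-yn-2-yl)oxy]benzaldehyde
Conditions: BnBr, K2CO3, DMF, rt
Reagents that add atoms: benzyl bromide, BrCc1ccccc1
Why: Williamson ether synthesis on the only remaining phenol, which gives a protecting group that is inert to fluoride and base and is removed later by hydrogenolysis.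

Step 3
Reactants: 4 3-(benzyloxy)-4-[(2-methylbut-3-yn-2-yl)oxy]benzaldehyde
Product: 5 8-(benzyloxy)-2,2-dimethyl-2H-chromene-6-carbaldehyde
Conditions: PhNEt2, 190 °C
Reagents that add atoms: none
Why: Aryl propargyl ether Claisen rearrangement: the [3,3] shift can only go to the free ortho carbon, and the allenylphenol formed should pass by 1,5-hydrogen shift and 6π oxa-electrocyclisation into the 2,2-dimethyl-2H-chromene.

Step 4
Reactants: 5 8-(benzyloxy)-2,2-dimethyl-2H-chromene-6-carbaldehyde
Product: 6 (3R,4R)-8-(benzyloxy)-3,4-epoxy-2,2-dimethylchromane-6-carbaldehyde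
Conditions: (R,R)-(salen)MnCl [(R,R)-N,N'-bis(3,5-di-tert-butylsalicylidene)-1,2-cyclohexanediaminomanganese chloride] (cat.), 4-phenylpyridine N-oxide, aq. NaOCl (pH 11.3), CH2Cl2, 0 °C
Reagents that add atoms: sodium hypochlorite, [Na+].[O-]Cl
Why: Jacobsen–Katsuki epoxidation: the oxo-manganese salen species transfers oxygen to the cis, aryl-conjugated C3=C4 bond, and the (R,R) ligand should direct it to the face that gives the (3R,4R) oxide, the sense known for 2,2-dimethylchromenes with this catalyst, while the formyl group should survive the buffered two-phase hypochlorite.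

Step 5
Reactants: 6 (3R,4R)-8-(benzyloxy)-3,4-epoxy-2,2-dimethylchromane-6-carbaldehyde
Product: 7 (3R,4S)-8-(benzyloxy)-3,4-dihydroxy-2,2-dimethylchromane-6-carbaldehyde
Conditions: HClO4 (cat.), THF–H2O, 0 °C → rt
Reagents that add atoms: water, O
Why: Acid-catalysed epoxide hydrolysis: water opens the protonated oxide at benzylic C4 from the face opposite the oxygen (C3 is neopentyl-like and the 6-formyl group disfavours a free cation), so C4 is inverted to S while C3 stays R and the trans diol results.

Step 6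
Reactants: 7 (3R,4S)-8-(benzyloxy)-3,4-dihydroxy-2,2-dimethylchromane-6-carbaldehyde
Product: 8 (3R,4S)-8-(benzyloxy)-3,4-bis(TBSO)-2,2-dimethylchromane-6-carbaldehyde
Conditions: TBSOTf (3 equiv), 2,6-lutidine, CH2Cl2, 0 °C → rt
Reagents that add atoms: tert-butyldimethylsilyl trifluoromethanesulfonate, CC(C)(C)[Si](C)(C)OS(=O)(=O)C(F)(F)F
Why: Silylation of both secondary alcohols with the silyl triflate, which is reactive enough for the hindered C3 hydroxyl next to the gem-dimethyl carbon, gives ethers that should resist the later Lewis acid, hydrogenation, alkoxide and fluoride-in-THF conditions.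

Step 7
Reactants: 8 (3R,4S)-8-(benzyloxy)-3,4-bis(TBSO)-2,2-dimethylchromane-6-carbaldehyde; 9 ethyl diazoacetate
Product: 10 ethyl 3-[(3R,4S)-8-(benzyloxy)-3,4-bis(TBSO)-2,2-dimethylchroman-6-yl]-3-oxopropanoate
Conditions: SnCl2 (cat.), CH2Cl2, rt
Reagents that add atoms: none
Why: Roskamp homologation: SnCl2 activates the aldehyde for addition of the diazo ester, and a 1,2-hydride shift with loss of N2 gives the β-keto ester directly.

Step 8
Reactants: 10 ethyl 3-[(3R,4S)-8-(benzyloxy)-3,4-bis(TBSO)-2,2-dimethylchroman-6-yl]-3-oxopropanoate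
Product: 11 ethyl (3S)-3-[(3R,4S)-8-(benzyloxy)-3,4-bis(TBSO)-2,2-dimethylchroman-6-yl]-3-hydroxypropanoate
Conditions: H2 (50 atm), RuCl2[(R)-BINAP] (cat.), EtOH, 50 °C
Reagents that add atoms: none
Why: Noyori asymmetric hydrogenation: the β-keto ester chelates ruthenium and the (R)-BINAP complex should add hydrogen to the ketone face that gives the (3S) carbinol (the spatial sense that gives (R)-3-hydroxybutanoate, S here because aryl outranks the CH2 group), under catalyst control and without touching benzyl or silyl ethers.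

**Aryne precursor fragment**

Step 9
Reactants: 12 4-(benzyloxy)phenol
Product: 13 4-(benzyloxy)-2-chlorophenol
Conditions: SO2Cl2 (1.0 equiv), (i-Bu)2NH (cat.), toluene, 60 °C
Reagents that add atoms: sulfuryl chloride, O=S(=O)(Cl)Cl
Why: Electrophilic aromatic chlorination: the para position is blocked and the amine–sulfuryl chloride system chlorinates ortho to the free hydroxyl, the strongest director.

Step 10
Reactants: 13 4-(benzyloxy)-2-chlorophenol
Product: 14 4-(benzyloxy)-2-bromo-6-chlorophenol
Conditions: NBS (1.0 equiv), i-Pr2NH (cat.), CH2Cl2, 0 °C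
Reagents that add atoms: N-bromosuccinimide, O=C1CCC(=O)N1Br
Why: Amine-catalysed electrophilic bromination with N-bromosuccinimide should go to the one remaining position ortho to the hydroxyl.

Step 11
Reactants: 14 4-(benzyloxy)-2-bromo-6-chlorophenol
Product: 17 4-(benzyloxy)-2-chloro-6-(trimethylsilyl)phenyl trifluoromethanesulfonate, via aryl trimethylsilyl ether 15 (not isolated), via lithium silylphenoxide 16 (not isolated)
Conditions: HMDS, THF, 65 °C, then evaporation; n-BuLi, THF, −78 °C; Tf2O, −78 → 0 °C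
Reagents that add atoms: hexamethyldisilazane, C[Si](C)(C)N[Si](C)(C)C; trifluoromethanesulfonic anhydride, O=S(=O)(OS(=O)(=O)C(F)(F)F)C(F)(F)F
Why: O-silylation, bromine–lithium exchange and retro-Brook 1,3-migration of silicon from oxygen to carbon give the ortho-silyl phenoxide, which is trapped as the triflate; chlorine and the benzyl ether are inert to n-BuLi at −78 °C.

**Union and endgame**

Step 12
Reactants: 11 ethyl (3S)-3-[(3R,4S)-8-(benzyloxy)-3,4-bis(TBSO)-2,2-dimethylchroman-6-yl]-3-hydroxypropanoate; 17 4-(benzyloxy)-2-chloro-6-(trimethylsilyl)phenyl trifluoromethanesulfonate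
Product: 20 (2S)-7-(benzyloxy)-2-[(3R,4S)-8-(benzyloxy)-3,4-bis(TBSO)-2,2-dimethylchroman-6-yl]-5-chlorochroman-4-one, via sodium alkoxide 18 (not isolated), via aryne 19 (not isolated)
Conditions: NaH (1.05 equiv), THF, 0 °C; then CsF, 18-crown-6, slow addition of 17 (1.5 equiv), THF, −20 °C → rt
Reagents that add atoms: none
Why: Proposed new method: fluoride strips the trimethylsilyl group from 17 and triflate leaves to give aryne 19, the sodium alkoxide 18 adds to the aryne carbon remote from chlorine (the future C8a), and the aryl anion created at C4a attacks the ester carbonyl and the tetrahedral intermediate expels ethoxide, so that O1–C8a and C4–C4a form and ring C closes in one flask. The closest known reaction type is the fluoride-induced aryne annulation of salicylate esters to xanthones, together with the aryne annulations of acrylic acids to 4-chromanones and of β-lactams to 2,3-dihydroquinolin-4-ones, none of which has been extended to the alkoxide of an aliphatic β-hydroxy ester. Ring C closes by 6-exo-trig acyl substitution. No stereocentre is created: the C2–O bond set in step 8 is never broken, so the (S) configuration should pass into the flavanone with retention. The step needs O-attack at C8a and C-acylation at C4a, which the C5 chlorine secures by distorting the aryne so that the nucleophile enters at the distal carbon and the charge develops next to the halogen, outweighing the weak opposite bias of the C7 benzyloxy group. It also needs acyl capture to outrun protonation, chloride loss from the ortho-chloroaryl anion, retro-aldol of 18 and base-induced reopening of ring C, hence the alkoxide made with NaH (H2 as the only co-product), aprotic THF at low temperature, and excess 17 to consume the ethoxide.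

Step 13
Reactants: 20 (2S)-7-(benzyloxy)-2-[(3R,4S)-8-(benzyloxy)-3,4-bis(TBSO)-2,2-dimethylchroman-6-yl]-5-chlorochroman-4-one
Product: 21 (2S)-2-[(3R,4S)-3,4-bis(TBSO)-8-hydroxy-2,2-dimethylchroman-6-yl]-7-hydroxychroman-4-one
Conditions: H2 (1 atm), 10% Pd/C, NaOAc, EtOAc–EtOH, rt
Reagents that add atoms: none
Why: Catalytic hydrogenolysis over palladium on carbon should cleave both aryl benzyl ethers and the ketone-activated C5–Cl bond in one operation, NaOAc taking up HCl without being basic enough to open ring C, and the silyl ether keeping the benzylic C4–O bond of the chromane from hydrogenolysis.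

Step 14
Reactants: 21 (2S)-2-[(3R,4S)-3,4-bis(TBSO)-8-hydroxy-2,2-dimethylchroman-6-yl]-7-hydroxychroman-4-one
Product: 22 (2S)-7-hydroxy-2-[(3R,4S)-3,4,8-trihydroxy-2,2-dimethylchroman-6-yl]chroman-4-one
Conditions: HF·pyridine, pyridine, THF, 0 °C → rt
Reagents that add atoms: none
Why: Fluoride-mediated desilylation with pyridine-buffered HF·pyridine removes both silyl ethers under non-basic conditions, so the base-labile C2 centre of the flavanone should not be epimerised.

**Compound list**

1 | 3,4-dihydroxybenzaldehyde | O=Cc1ccc(O)c(O)c1 | starting material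
2 | 3-chloro-3-methylbut-1-yne | CC(C)(Cl)C#C | starting material
3 | 3-hydroxy-4-[(2-methylbut-3-yn-2-yl)oxy]benzaldehyde | CC(C)(C#C)Oc1ccc(C=O)cc1O | intermediate
4 | 3-(benzyloxy)-4-[(2-methylbut-3-yn-2-yl)oxy]benzaldehyde | CC(C)(C#C)Oc1ccc(C=O)cc1OCc1ccccc1 | intermediate
5 | 8-(benzyloxy)-2,2-dimethyl-2H-chromene-6-carbaldehyde | CC1(C)C=Cc2cc(C=O)cc(OCc3ccccc3)c2O1 | intermediate
6 | (3R,4R)-8-(benzyloxy)-3,4-epoxy-2,2-dimethylchromane-6-carbaldehyde | CC1(C)Oc2c(OCc3ccccc3)cc(C=O)cc2[C@H]4O[C@@H]14 | intermediate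
7 | (3R,4S)-8-(benzyloxy)-3,4-dihydroxy-2,2-dimethylchromane-6-carbaldehyde | CC1(C)Oc2c(OCc3ccccc3)cc(C=O)cc2[C@H](O)[C@H]1O | intermediate
8 | (3R,4S)-8-(benzyloxy)-3,4-bis[(tert-butyldimethylsilyl)oxy]-2,2-dimethylchromane-6-carbaldehyde | CC1(C)Oc2c(OCc3ccccc3)cc(C=O)cc2[C@H](O[Si](C)(C)C(C)(C)C)[C@H]1O[Si](C)(C)C(C)(C)C | intermediate
9 | ethyl diazoacetate | CCOC(=O)C=[N+]=[N-] | starting material
10 | ethyl 3-{(3R,4S)-8-(benzyloxy)-3,4-bis[(tert-butyldimethylsilyl)oxy]-2,2-dimethylchroman-6-yl}-3-oxopropanoate | CC1(C)Oc2c(OCc3ccccc3)cc(C(=O)CC(=O)OCC)cc2[C@H](O[Si](C)(C)C(C)(C)C)[C@H]1O[Si](C)(C)C(C)(C)C | intermediate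
11 | ethyl (3S)-3-{(3R,4S)-8-(benzyloxy)-3,4-bis[(tert-butyldimethylsilyl)oxy]-2,2-dimethylchroman-6-yl}-3-hydroxypropanoate | CC1(C)Oc2c(OCc3ccccc3)cc([C@@H](O)CC(=O)OCC)cc2[C@H](O[Si](C)(C)C(C)(C)C)[C@H]1O[Si](C)(C)C(C)(C)C | intermediate
12 | 4-(benzyloxy)phenol | Oc1ccc(OCc2ccccc2)cc1 | starting material
13 | 4-(benzyloxy)-2-chlorophenol | Oc1ccc(OCc2ccccc2)cc1Cl | intermediate
14 | 4-(benzyloxy)-2-bromo-6-chlorophenol | Oc1c(Br)cc(OCc2ccccc2)cc1Cl | intermediate
15 | [4-(benzyloxy)-2-bromo-6-chlorophenoxy]trimethylsilane | C[Si](C)(C)Oc1c(Br)cc(OCc2ccccc2)cc1Cl | intermediate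
16 | lithium 4-(benzyloxy)-2-chloro-6-(trimethylsilyl)phenolate | [Li+].[O-]c1c(Cl)cc(OCc2ccccc2)cc1[Si](C)(C)C | intermediate
17 | 4-(benzyloxy)-2-chloro-6-(trimethylsilyl)phenyl trifluoromethanesulfonate | C[Si](C)(C)c1cc(OCc2ccccc2)cc(Cl)c1OS(=O)(=O)C(F)(F)F | intermediate
18 | sodium alkoxide of 11, sodium (1S)-1-{(3R,4S)-8-(benzyloxy)-3,4-bis[(tert-butyldimethylsilyl)oxy]-2,2-dimethylchroman-6-yl}-3-ethoxy-3-oxopropan-1-olate | CC1(C)Oc2c(OCc3ccccc3)cc([C@@H]([O-])CC(=O)OCC)cc2[C@H](O[Si](C)(C)C(C)(C)C)[C@H]1O[Si](C)(C)C(C)(C)C.[Na+] | intermediate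
19 | 5-(benzyloxy)-3-chlorobenzyne (5-(benzyloxy)-3-chloro-1,2-didehydrobenzene) | ClC1=CC(OCc2ccccc2)=CC#C1 | intermediate
20 | (2S)-7-(benzyloxy)-2-{(3R,4S)-8-(benzyloxy)-3,4-bis[(tert-butyldimethylsilyl)oxy]-2,2-dimethylchroman-6-yl}-5-chlorochroman-4-one | CC1(C)Oc2c(OCc3ccccc3)cc([C@@H]3CC(=O)c4c(Cl)cc(OCc5ccccc5)cc4O3)cc2[C@H](O[Si](C)(C)C(C)(C)C)[C@H]1O[Si](C)(C)C(C)(C)C | intermediate
21 | (2S)-2-{(3R,4S)-3,4-bis[(tert-butyldimethylsilyl)oxy]-8-hydroxy-2,2-dimethylchroman-6-yl}-7-hydroxychroman-4-one | CC1(C)Oc2c(O)cc([C@@H]3CC(=O)c4ccc(O)cc4O3)cc2[C@H](O[Si](C)(C)C(C)(C)C)[C@H]1O[Si](C)(C)C(C)(C)C | intermediate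
22 | (2S)-7-hydroxy-2-[(3R,4S)-3,4,8-trihydroxy-2,2-dimethylchroman-6-yl]chroman-4-one | CC1(C)Oc2c(O)cc([C@@H]3CC(=O)c4ccc(O)cc4O3)cc2[C@H](O)[C@H]1O | target

Total step count: 14. Longest linear sequence: 11 steps (steps 1 to 8, then 12 to 14).

**Steps most likely to fail**

Step 12. The aryl anion may be protonated before it reaches the ester, so that ring C stays open. The alkoxide may undergo reversible retro-aldol cleavage, which erodes the C2 configuration. Ring C may reopen under the basic conditions. The fallback uses known chemistry, sets out from 10 and returns at 21. Hydrogenation of 10 with the enantiomeric catalyst RuCl2[(S)-BINAP] should give the epimeric ethyl (3R)-hydroxy ester F1. Aminolysis with MeNHOMe·HCl and i-PrMgCl should convert it into the Weinreb amide F2. The C,O-dilithio derivative of 5-(benzyloxy)-2-bromophenol (n-BuLi, two equivalents, THF, −78 °C) should add to it to give the 2-hydroxyaryl β-hydroxy ketone F3. Intramolecular Mitsunobu etherification (PPh3, diisopropyl azodicarboxylate, THF, 0 °C) should close ring C with inversion at the carbinol carbon to give the chlorine-free (2S)-7-(benzyloxy)flavanone F4. Hydrogenolysis of its two benzyl ethers (H2, Pd/C, EtOAc) leads to 21.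

Step 7. Addition of the diazo ester to the electron-rich aryl aldehyde may be slow, and migration of the aryl group may compete with the hydride shift. The fallback sets out from 8 and returns at 10. Aldol addition of the lithium enolate of ethyl acetate (LDA, EtOAc, THF, −78 °C) should give the β-hydroxy ester F5 as a mixture of carbinol epimers. Dess–Martin oxidation (NaHCO3, CH2Cl2) then gives 10.

Step 5. Partial ionisation at benzylic C4, assisted by the ring oxygen O1, may let water enter from both faces and so lose the anti selectivity. The fallback sets out from 6 and returns at 7. Buffered acetolysis (CsOAc, AcOH, DMF, 50 °C), in which acetate opens the oxide at C4 by direct SN2 displacement, should give the trans hydroxy acetate F6. Methanolysis (K2CO3, MeOH, rt) then gives 7.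

Further compounds
F1 | step 12 | ethyl (3R)-3-{(3R,4S)-8-(benzyloxy)-3,4-bis[(tert-butyldimethylsilyl)oxy]-2,2-dimethylchroman-6-yl}-3-hydroxypropanoate | CC1(C)Oc2c(OCc3ccccc3)cc([C@H](O)CC(=O)OCC)cc2[C@H](O[Si](C)(C)C(C)(C)C)[C@H]1O[Si](C)(C)C(C)(C)C
F2 | step 12 | (3R)-3-{(3R,4S)-8-(benzyloxy)-3,4-bis[(tert-butyldimethylsilyl)oxy]-2,2-dimethylchroman-6-yl}-3-hydroxy-N-methoxy-N-methylpropanamide | CC1(C)Oc2c(OCc3ccccc3)cc([C@H](O)CC(=O)N(C)OC)cc2[C@H](O[Si](C)(C)C(C)(C)C)[C@H]1O[Si](C)(C)C(C)(C)C
F3 | step 12 | (3R)-1-[4-(benzyloxy)-2-hydroxyphenyl]-3-{(3R,4S)-8-(benzyloxy)-3,4-bis[(tert-butyldimethylsilyl)oxy]-2,2-dimethylchroman-6-yl}-3-hydroxypropan-1-one | CC1(C)Oc2c(OCc3ccccc3)cc([C@H](O)CC(=O)c3ccc(OCc4ccccc4)cc3O)cc2[C@H](O[Si](C)(C)C(C)(C)C)[C@H]1O[Si](C)(C)C(C)(C)C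
F4 | step 12 | (2S)-7-(benzyloxy)-2-{(3R,4S)-8-(benzyloxy)-3,4-bis[(tert-butyldimethylsilyl)oxy]-2,2-dimethylchroman-6-yl}chroman-4-one | CC1(C)Oc2c(OCc3ccccc3)cc([C@@H]3CC(=O)c4ccc(OCc5ccccc5)cc4O3)cc2[C@H](O[Si](C)(C)C(C)(C)C)[C@H]1O[Si](C)(C)C(C)(C)C
F5 | step 7 | ethyl 3-{(3R,4S)-8-(benzyloxy)-3,4-bis[(tert-butyldimethylsilyl)oxy]-2,2-dimethylchroman-6-yl}-3-hydroxypropanoate, both carbinol epimers | CC1(C)Oc2c(OCc3ccccc3)cc(C(O)CC(=O)OCC)cc2[C@H](O[Si](C)(C)C(C)(C)C)[C@H]1O[Si](C)(C)C(C)(C)C
F6 | step 5 | (3R,4S)-8-(benzyloxy)-6-formyl-3-hydroxy-2,2-dimethylchroman-4-yl acetate | CC1(C)Oc2c(OCc3ccccc3)cc(C=O)cc2[C@H](OC(C)=O)[C@H]1O
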